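The pitfall here is to count partner by what was weighed in. The flasks and the earlier runs are these:

| flask | starting material | partner | temperature | remark | time |
|---|---|---|---|---|---|
| birch | 2.0 × 10⁻⁴ M | 0.40 mM | 10 °C | run made earlier |  |
| larch | 2.0 × 10⁻⁴ M | 0.60 mM | 43 °C | run made earlier |  |
| elm | 1.0 × 10⁻⁴ M | 0.80 mM | 10 °C | run made earlier |  |
| amber | 2.0 × 10⁻⁴ M | 0.800 mM | 55 °C |  | 2.0 min |
| green | 2.0 × 10⁻⁴ M | 0.800 mM |  | at −5 °C until 40 s, from then on at 55 °C | 2.0 min |
| red | 2.0 × 10⁻⁴ M | 0.800 mM | −5 °C |  | 2.0 min |
| blue | 2.0 × 10⁻⁴ M | 0.800 mM | 25 °C |  | 2.0 min |

| run | time / min | mono adduct / % | double product / % |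
|---|---|---|---|
| birch | 1.50 | 32.9 | 10.0 |
| birch | 2.50 | 29.5 | 11.0 |
| birch | 4.00 | 23.2 | 8.4 |
| birch | 6.00 | 20.2 | 11.4 |
| birch | 10.0 | 11.7 | 9.1 |
| birch | 12.0 | 12.0 | 12.1 |
| birch | 15.0 | 7.5 | 12.7 |
| larch | 0.333 | 19.2 | 2.3 |
| larch | 0.667 | 10.2 | 2.7 |
| larch | 0.833 | 10.2 | 2.4 |
| larch | 1.33 | 5.6 | 3.8 |
| larch | 2.00 | 2.3 | 4.3 |
| larch | 2.50 | 4.0 | 4.5 |
| elm | 3.00 | 36.7 | 38.8 |
| elm | 6.00 | 35.4 | 39.8 |
| elm | 10.0 | 30.7 | 39.9 |
| elm | 12.0 | 31.3 | 40.1 |
| elm | 15.0 | 31.0 | 36.2 |

(readings scatter by 1 percentage point)

- percent here means starting material units held: one side product counts as two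

* the flask that comes out highest in share of mono adduct in all that became mono adduct or double product or triple product or isomer of the product or side product, or "all alike" when all lie within 1.5 percentage points (amber / green / red / blue / all alike)
* share of mono adduct in all that became mono adduct or double product or triple product or isomer of the product or side product, amber
* share of mono adduct in all that became mono adduct or double product or triple product or isomer of the product or side product, green
* share of mono adduct in all that became mono adduct or double product or triple product or isomer of the product or side product, red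
* share of mono adduct in all that became mono adduct or double product or triple product or isomer of the product or side product, blue

The elm run looks contradictory. It held 8.00 partner per starting material, yet double product read 38.8% at 3.00 min and 36.2% at 15.0 min, while mono adduct read 36.7% and 31.0% at those times. So double product in elm did not climb although mono adduct stood beside it and the partner charged was far beyond what the products hold.

I reckoned what the products do hold, one partner in mono adduct and two in double product. This partner yield, the fraction of charged partner found in mono and double product at the first reading, read 26.4% in birch, 14.3% in elm and 7.93% in larch. These are readings and floors, since side product is not counted. So in elm 85.7% of the partner charged stood outside these two products at that reading. Larch, hotter than birch and with a larger partner charge, read the lower yield.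

For red, colder than birch and charged with the same starting material but more partner, I took birch's yield as a rough estimate, which gives a reach of 1.06 partner per starting material. The statistical case is my zero: two equal sites, hit blindly, put mono adduct at its best at reach one. At my reach, mono adduct holds 64.0% of mono plus double product. Side product lowers the asked share by an amount I could not read. Since larch's mono adduct fell to 2.3% by 2.00 min, I put red highest.

The forecast gave 4.5% for amber, 4% for green, 21% for red and 42% for blue, with blue highest, noting that “Double stays flat while mono falls”.

The flasks gave 1.71% for amber, 22.0% for green, 50.8% for red and 29.5% for blue, so red is highest.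

    partner → decomposed reagent (k = 0.0934 /s, Ea = 70.0 kJ/mol)
    mono adduct ⇌ isomer of the product (K = 0.960, k = 0.00163 /s, Ea = 91.0 kJ/mol, ΔH = −53.0 kJ/mol)
    starting material + partner → mono adduct + by-product (k = 190 /M/s, Ea = 40.0 kJ/mol)
    partner + double product → triple product + by-product (k = 19.7 /M/s, Ea = 43.0 kJ/mol)
    starting material + mono adduct → side product (k = 111 /M/s, Ea = 36.0 kJ/mol)
    partner + mono adduct → double product + by-product (k = 82.0 /M/s, Ea = 41.0 kJ/mol)
    (constants at 25 °C)

Red held mono adduct 44.7% and double product 28.0% at 2.00 min, with 41% of its partner left. That is a reach of 1.01 against my 1.06, and a share of 61.5% against 64.0%. The neighbour of red charged with 3.2 × 10⁻⁴ M of partner gets, at the same yield, a reach of 0.423 and a share of 88.2%. That neighbour held mono adduct 35.1% and double product 6.74%, a reach of 0.486 and a share of 83.9%, and its asked share was 60.8%.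

The numbers in the tables come from a simulation on assumed constants; scatter was added.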